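# Proposed synthesis of CNP0291478.1 (compound 31) by aryne insertion into methylmalonate

## Analysis of the target

The target 31 is a 2H-chromen-2-one whose benzene ring (ring A, C4a to C8a) carries no hydrogen. The lactone ring B is fused at C4a/C8a, C5 bears a 3-hydroxybutan-2-yl chain, C6 and C8 bear methyl groups and C7 a free phenol. C3 of ring B is bonded to C6 of a 2-methyl-2,3-dihydro-4H-pyran-4-one (ring C).

There are three stereocenters. C2 of ring C is R. In the side chain the benzylic carbon is R and the carbinol carbon is S, a threo pair, which becomes a trans-3,4-dimethyl lactone if the hydroxyl is tied back to the C4 carbon. The ring C center is remote from this pair and must be set independently.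

The sensitive groups are the following. Ring C is a vinylogous ester that amines can open and whose stereocenter can be lost by base-induced retro-oxa-Michael opening. The coumarin lactone and the phenol are further sensitive sites. The side-chain hydroxyl closes to a six-membered lactol on any precursor with C4 at the aldehyde level.

The main difficulty is the hexasubstituted ring A with two different carbon substituents on neighbouring carbons. C5 is meta to both ring oxygens (on C7 and C8a), so no electrophilic substitution can deliver the side-chain carbon there. The strategy rests on this feature: C4a and C5 are adjacent, and the oxygen on C8a, next to C4a, polarizes an aryne spanning C4a–C5. A carbon nucleophile therefore enters at C5, and the aryl anion left at C4a captures the carbon that becomes C4.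

## Retrosynthetic reasoning

**Ring B (C3–C4 and O1–C2).** Target 31 is cut into the salicylaldehyde 29, stored as its lactol 20, and the dihydropyranonylacetate 28. The coumarin double bond and lactone are what a Knoevenagel condensation followed by lactonization produces. The cut separates the two stereochemical domains, and ring C arrives complete and meets only one mild step. The forward reaction must open the lactol, condense at the aldehyde, close the lactone with the C8a hydroxyl and thereby release the side-chain hydroxyl.

**Ring C.** Acetate 28 is the cyclodehydration product of hydroxy diketo ester 27, obtained from silyl ether 26. Cutting 26 between C4 and C5 of the chain gives Weinreb amide 23 and the dianion 25 of methyl acetoacetate 24. Amide 23 comes from ester 22 and from methyl (R)-3-hydroxybutanoate 21, whose stereocenter carries the ring oxygen and is never broken.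

**Oxidation level and phenols.** Lactol 20 is the half-reduced form of lactone 19, and 19 is the bis-demethylated form of 18. The lactone is kept as long as possible because it protects the side-chain hydroxyl and the C4 carbon together and makes the bicycle rigid.

**C6 methyl.** Lactone 18 is cut at the C–CH3 bond of the last ring position, back to bromide 17 and to 16. That position is the only free ring carbon and is ortho and para to the two methoxy groups, so halogenation there is unambiguous. Holding the methyl back keeps the aryne trisubstituted, so the nucleophile enters beside a hydrogen.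

**Both side-chain stereocenters.** Lactone 16 is opened at the ring C–O bond to hydroxy ester 15, and 15 is taken back to the racemic ketone 14. One reduction of the epimerizable α-aryl ketone sets the carbinol center and selects the benzylic configuration. Ketone 14 comes from Weinreb amide 13 and this from diester 12, whose two esters differ sharply in hindrance.

**Key disconnection.** Diester 12 is cut at the bond from C5 to the benzylic carbon and at the bond from C4a to the ester carbon. Both bonds come from one reagent, dimethyl methylmalonate 9, inserted into aryne 10. Aryne 10 is released from silyl triflate 8 and passes through benzocyclobutenoxide 11. The methyl group of 9 becomes the benzylic methyl group.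

**Aryne precursor.** Triflate 8 derives from bromophenol 5 by silylation (6), retro-Brook shift (7) and triflation. Bromophenol 5 comes from phenol 4 by bromination, and 4 from the commercial bromide 1 through aryllithium 2 and borate 3.

## Alternatives that were turned down

**Alternative 1:** Ring A would be built by cutting C5–C6 and C8–C8a. A ketone enolate supplying C6, C7, C8 and both ring methyl groups adds to the alkylidene malonate A2, and a Claisen closure gives the cyclohexane-1,3-dione A1. A1 is aromatized later.
- For it: the side-chain stereocenters come from a chiral aldehyde, so no dynamic reduction is needed. Both ring methyl groups and the C4 ester are placed by construction, so no late methylation or demethylation is needed. On these points it is stronger than the chosen route.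
- Against it: the benzylic stereocenter of A2 is γ to two esters and can be lost by deconjugation under the basic Michael conditions. The Michael addition joins a substituted enolate carbon to a β-carbon that carries a branched substituent. The later dehydrogenation of a fully substituted dione must be done in the presence of a silyl ether.
- Comparison: the chosen route instead forms the two critical bonds on a flat arene at unhindered positions and confines the stereochemical risk to one catalytic step of a known class.

**Alternative 2:** Ring B would be cut at C4–C4a and O1–C2. The resorcinol A4 attacks the aminomethylene carbon of enamino ester A5 under acid, dimethylamine leaves and the lactone closes to the acetate A3.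
- For it: it is the most convergent plan, avoids the lactol and the hydride reduction of a free phenol lactone, and ring A has only one free carbon, so the site of attack is unambiguous. It is stronger than the chosen route in step economy of the end game.
- Against it: the C4–C4a bond must form by electrophilic substitution at a carbon flanked by the branched side chain. The acid needed threatens ring C and the benzylic acetate. The final deacetylation must spare a coumarin and a vinylogous ester. A4 with both stereocenters still has to be made, so the stereochemical problem is not addressed.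
- Comparison: the chosen route makes the C4–C4a bond first, through an aryl anion that is indifferent to hindrance, and closes ring B from an aldehyde.

**Alternative 3:** Ring A would be cut at C5–C6 and C4a–C8a. Diene A8 and ynoate A7 undergo a Diels–Alder reaction, and loss of methanol and silanol gives the benzoate A6.
- For it: all six substituents and the free phenols arrive in one step, the stereocenters come from the chiral pool, and the polarity of both partners fixes the regiochemistry. It is stronger in convergence and needs no protecting-group removal on ring A.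
- Against it: the bond to C5 joins a methyl-bearing diene terminus to an alkyne carbon with a branched substituent, so heating is needed. The propargylic stereocenter of A7 is γ to the ester and can isomerize through the allene. A7 itself needs a multistep synthesis with two stereocenters.
- Comparison: the chosen route reaches its aromatic core in four steps from a cheap bromide and forms every ring A bond at an unhindered center.

Key step: step 4

**Assumptions.**
- The sense of induction in step 7 is assigned by analogy with hydrogenations of methyl ketones bearing one large substituent, where the (R)-diphosphine/(R)-diamine pair gives the (S)-carbinol; if the mirror-image lactone forms, the enantiomeric complex is used.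
- Lactol 20 is carried as the equilibrium mixture of its two C1 epimers and its open form 29, all of which converge in step 16.

## Route

**Step 1**
Reactants: 1 5-bromo-1,3-dimethoxy-2-methylbenzene
Product: 4 3,5-dimethoxy-4-methylphenol, via aryllithium 2 (not isolated), via lithium aryltrimethoxyborate 3 (not isolated)
Conditions: n-BuLi, THF, −78 °C; B(OMe)3, −78 °C → rt; 30% H2O2, aq. NaOH, 0 °C → rt
Reagents that add atoms: hydrogen peroxide, OO
Why: Bromine–lithium exchange is faster than ortho-lithiation by the methoxy groups; the aryllithium is trapped as the borate and the C–B bond is oxidized to C–O (boronate oxidation), a standard halide-to-phenol sequence.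

**Step 2**
Reactants: 4 3,5-dimethoxy-4-methylphenol
Product: 5 2-bromo-3,5-dimethoxy-4-methylphenol
Conditions: NBS (1.0 equiv), CH2Cl2, −78 → 0 °C
Reagents that add atoms: N-bromosuccinimide, O=C1CCC(=O)N1Br
Why: Electrophilic aromatic bromination; the two free positions are equivalent and activated by the ortho hydroxyl and the ortho/para methoxy groups, and one equivalent at low temperature should stop at the monobromide.

**Step 3**
Reactants: 5 2-bromo-3,5-dimethoxy-4-methylphenol
Product: 8 3,5-dimethoxy-4-methyl-2-(trimethylsilyl)phenyl trifluoromethanesulfonate, via aryl trimethylsilyl ether 6 (not isolated), via lithium 2-silylphenoxide 7 (not isolated)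
Conditions: HMDS, THF, 65 °C, volatiles removed; n-BuLi, THF, −100 °C; Tf2O, −100 °C → rt
Reagents that add atoms: hexamethyldisilazane, C[Si](C)(C)N[Si](C)(C)C; trifluoromethanesulfonic anhydride, O=S(=O)(OS(=O)(=O)C(F)(F)F)C(F)(F)F
Why: After O-silylation, bromine–lithium exchange triggers the 1,3 O→C silyl shift (retro-Brook rearrangement) and the resulting phenoxide is triflated on oxygen; this is the standard entry to 2-silylaryl triflates.

**Step 4**
Reactants: 8 3,5-dimethoxy-4-methyl-2-(trimethylsilyl)phenyl trifluoromethanesulfonate; 9 dimethyl methylmalonate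
Product: 12 methyl 2,4-dimethoxy-6-(1-methoxy-1-oxopropan-2-yl)-3-methylbenzoate (racemic), via 3,5-dimethoxy-4-methylbenzyne 10 (not isolated), via caesium benzocyclobutenoxide 11 (not isolated)
Conditions: CsF (3 equiv), 9 (1.5 equiv), MeCN, 80 °C
Reagents that add atoms: none
Why: Fluoride attacks silicon and triflate leaves, giving aryne 10, while fluoride (and later the product enolate) deprotonates 9. The tertiary malonate carbanion adds to the aryne carbon that carried the triflate (C5 of the target), and the aryl anion formed next to the methoxy group attacks one ester carbonyl to give the four-membered alkoxide 11. This opens by cleaving the former malonate C–C bond to the aryl ester and an ester enolate, which is protonated to 12; the closest known reaction is aryne insertion into the C–C σ-bond of malonates and β-keto esters (acyl-alkylation of arynes). No ring remains in the product: the four-membered ring closes 4-exo-trig and opens in the same operation. The benzylic stereocenter is formed by enolate protonation, is not controlled and is racemic; it is corrected in step 7. The step needs regioselective addition to the unsymmetrical aryne, which the inductively withdrawing methoxy group beside one aryne carbon secures by stabilizing the developing anion there and directing the nucleophile to the distal carbon flanked only by hydrogen. It also needs acyl transfer to outrun protonation of the aryl anion, which the aprotic medium and the ester held three atoms away should secure.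

**Step 5**
Reactants: 12 methyl 2,4-dimethoxy-6-(1-methoxy-1-oxopropan-2-yl)-3-methylbenzoate
Product: 13 methyl 2,4-dimethoxy-6-{1-[methoxy(methyl)amino]-1-oxopropan-2-yl}-3-methylbenzoate (racemic)
Conditions: MeNHOMe·HCl (3 equiv), AlMe3 (3 equiv), CH2Cl2, 0 °C → rt; 1 M HCl
Reagents that add atoms: N,O-dimethylhydroxylamine hydrochloride, CNOC.Cl
Why: Aluminium amide aminolysis (Weinreb amide formation) is not basic enough to enolize the α-aryl ester; it attacks the aliphatic ester only, because the benzoate is shielded by a methoxy group and the branched side chain.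

**Step 6**
Reactants: 13 Weinreb amide
Product: 14 methyl 2,4-dimethoxy-3-methyl-6-(3-oxobutan-2-yl)benzoate (racemic)
Conditions: MeMgBr (2 equiv), THF, −20 → 0 °C; 1 M HCl, 0 °C
Reagents that add atoms: methylmagnesium bromide, C[Mg]Br
Why: Grignard addition to a Weinreb amide stops at the chelated tetrahedral intermediate, which gives the methyl ketone only on work-up; the di-ortho-substituted benzoate should not react at 0 °C.

**Step 7**
Reactants: 14 methyl 2,4-dimethoxy-3-methyl-6-(3-oxobutan-2-yl)benzoate
Product: 16 (3S,4R)-6,8-dimethoxy-3,4,7-trimethyl-3,4-dihydro-1H-isochromen-1-one, via hydroxy ester 15 (not isolated)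
Conditions: RuCl2[(R)-xylbinap][(R)-daipen] (1 mol%), t-BuOK (0.2 equiv), H2 (8 atm), i-PrOH, 25 °C; then TsOH·H2O (cat.), PhMe, 50 °C
Reagents that add atoms: none
Why: Dynamic kinetic resolution by bifunctional diphosphine/diamine ruthenium hydrogenation, a known way to set both centers of racemic acyclic α-aryl methyl ketones: t-BuOK equilibrates the two enantiomers of 14 through the enolate faster than either is reduced. The catalyst should reduce the (R)-ketone faster, with hydride delivered to the Felkin–Anh face anti to the aryl group, which sets the carbinol center as S beside the R benzylic center (threo). The hydroxyl then closes onto the neighbouring ester to give the trans-lactone.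

**Step 8**
Reactants: 16 (3S,4R)-6,8-dimethoxy-3,4,7-trimethyl-3,4-dihydro-1H-isochromen-1-one
Product: 17 (3S,4R)-5-bromo-6,8-dimethoxy-3,4,7-trimethyl-3,4-dihydro-1H-isochromen-1-one
Conditions: NBS (1.05 equiv), MeCN, 0 °C → rt, dark
Reagents that add atoms: N-bromosuccinimide, O=C1CCC(=O)N1Br
Why: Electrophilic bromination at the only free ring position, ortho and para to the two methoxy groups and meta to the acyl group; polar solvent and darkness suppress benzylic radical bromination.

**Step 9**
Reactants: 17 bromolactone
Product: 18 (3S,4R)-6,8-dimethoxy-3,4,5,7-tetramethyl-3,4-dihydro-1H-isochromen-1-one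
Conditions: MeB(OH)2 (3 equiv), Pd(OAc)2 (5 mol%), SPhos (10 mol%), K3PO4, PhMe/H2O, 100 °C; acidic work-up
Reagents that add atoms: methylboronic acid, CB(O)O
Why: Suzuki–Miyaura methylation; the dialkylbiarylphosphine allows oxidative addition and reductive elimination at the di-ortho-substituted bromide. Any lactone opened by the base recloses on acidification, and the stereocenters are not involved.

**Step 10**
Reactants: 18 dimethoxy lactone
Product: 19 (3S,4R)-6,8-dihydroxy-3,4,5,7-tetramethyl-3,4-dihydro-1H-isochromen-1-one
Conditions: BBr3 (5 equiv), CH2Cl2, −78 °C → rt; H2O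
Reagents that add atoms: none
Why: Lewis-acid ether cleavage: boron coordinates each methoxy oxygen and bromide removes the methyl group by SN2. The lactone, deactivated by coordination, and its two stereocenters are not part of the reaction.

**Step 11**
Reactants: 19 dihydroxy lactone
Product: 20 (3S,4R)-3,4,5,7-tetramethyl-3,4-dihydro-1H-isochromene-1,6,8-triol (lactol, both C1 epimers)
Conditions: i-Bu2AlH (3.5 equiv), CH2Cl2/THF, −78 °C; aq. potassium sodium tartrate
Reagents that add atoms: none
Why: Partial reduction of a lactone to the lactol: two hydride equivalents are consumed by the phenols, and the tetrahedral aluminium alkoxide formed by the third should be stable at −78 °C until hydrolysis.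

**Step 12**
Reactants: 21 methyl (R)-3-hydroxybutanoate
Product: 22 methyl (3R)-3-[(tert-butyldimethylsilyl)oxy]butanoate
Conditions: TBSCl, imidazole, DMF, rt
Reagents that add atoms: tert-butyldimethylsilyl chloride, CC(C)(C)[Si](C)(C)Cl
Why: Silyl ether formation at the secondary alcohol; the stereocenter is not involved.

**Step 13**
Reactants: 22 silyl ether ester
Product: 23 (3R)-3-[(tert-butyldimethylsilyl)oxy]-N-methoxy-N-methylbutanamide
Conditions: MeNHOMe·HCl (1.5 equiv), i-PrMgCl (3 equiv), THF, −20 → 0 °C; aq. NH4Cl
Reagents that add atoms: N,O-dimethylhydroxylamine hydrochloride, CNOC.Cl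
Why: Magnesium amide aminolysis of an unhindered ester gives the Weinreb amide at low temperature, where β-elimination of the silyloxy group should not compete.

**Step 14**
Reactants: 23 Weinreb amide; 24 methyl acetoacetate
Product: 26 methyl (7R)-7-[(tert-butyldimethylsilyl)oxy]-3,5-dioxooctanoate, via dilithium dianion 25 (not isolated)
Conditions: 24 (2.2 equiv), LiN(i-Pr)2 (4.5 equiv), THF, 0 °C; 23, −78 → 0 °C; 1 M HCl to pH 4, 0 °C
Reagents that add atoms: none
Why: Claisen-type γ-acylation of the acetoacetate dianion: the more nucleophilic terminal carbanion attacks the Weinreb amide, and the chelated adduct survives until work-up, so the acidic product cannot quench the dianion.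

**Step 15**
Reactants: 26 silyloxy diketo ester
Product: 28 methyl 2-[(2R)-2-methyl-4-oxo-3,4-dihydro-2H-pyran-6-yl]acetate, via hydroxy diketo ester 27 (not isolated)
Conditions: 48% aq. HF, MeCN, 0 °C → rt
Reagents that add atoms: none
Why: Acid removes the silyl group and the freed hydroxyl adds to the C3 ketone (six-membered hemiketal), which dehydrates to the vinylogous ester; closure onto the ester would need an eight-membered ring. The stereocenter keeps its C–O bond.

**Step 16**
Reactants: 20 lactol; 28 methyl 2-[(2R)-2-methyl-4-oxo-3,4-dihydro-2H-pyran-6-yl]acetate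
Product: 31 7-hydroxy-5-[(2R,3S)-3-hydroxybutan-2-yl]-6,8-dimethyl-3-[(2R)-2-methyl-4-oxo-3,4-dihydro-2H-pyran-6-yl]-2H-chromen-2-one, via hydroxy aldehyde 29 (not isolated), via alkylidene ester 30 (not isolated)
Conditions: piperidine (0.2 equiv), AcOH (0.2 equiv), EtOH, 60 °C
Reagents that add atoms: none
Why: Knoevenagel condensation of the open aldehyde tautomer with the methylene activated by the ester and the vinylogous ester, followed by lactonization of the ortho phenol onto the methyl ester (coumarin synthesis). The coumarin is the thermodynamic sink and releases the side-chain hydroxyl; buffered amine catalysis is chosen to spare the base-sensitive stereocenter of ring C.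

## Compound list

1 | 5-bromo-1,3-dimethoxy-2-methylbenzene | COc1cc(Br)cc(OC)c1C | starting material
2 | (3,5-dimethoxy-4-methylphenyl)lithium | [Li]c1cc(OC)c(C)c(OC)c1 | intermediate
3 | lithium trimethoxy(3,5-dimethoxy-4-methylphenyl)borate | [Li+].CO[B-](OC)(OC)c1cc(OC)c(C)c(OC)c1 | intermediate
4 | 3,5-dimethoxy-4-methylphenol | COc1cc(O)cc(OC)c1C | intermediate
5 | 2-bromo-3,5-dimethoxy-4-methylphenol | COc1cc(O)c(Br)c(OC)c1C | intermediate
6 | (2-bromo-3,5-dimethoxy-4-methylphenoxy)trimethylsilane | COc1cc(O[Si](C)(C)C)c(Br)c(OC)c1C | intermediate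
7 | lithium 3,5-dimethoxy-4-methyl-2-(trimethylsilyl)phenoxide | [Li+].[O-]c1cc(OC)c(C)c(OC)c1[Si](C)(C)C | intermediate
8 | 3,5-dimethoxy-4-methyl-2-(trimethylsilyl)phenyl trifluoromethanesulfonate | COc1cc(OS(=O)(=O)C(F)(F)F)c([Si](C)(C)C)c(OC)c1C | intermediate
9 | dimethyl methylmalonate | COC(=O)C(C)C(=O)OC | starting material
10 | 3,5-dimethoxy-4-methylbenzyne | COC1=C(C)C(OC)=CC#C1 | intermediate
11 | caesium 3,5,7-trimethoxy-8-(methoxycarbonyl)-4,8-dimethylbicyclo[4.2.0]octa-1,3,5-trien-7-olate | [Cs+].COC(=O)C1(C)c2cc(OC)c(C)c(OC)c2C1([O-])OC | intermediate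
12 | methyl 2,4-dimethoxy-6-(1-methoxy-1-oxopropan-2-yl)-3-methylbenzoate (racemic) | COC(=O)C(C)c1cc(OC)c(C)c(OC)c1C(=O)OC | intermediate
13 | methyl 2,4-dimethoxy-6-{1-[methoxy(methyl)amino]-1-oxopropan-2-yl}-3-methylbenzoate (racemic) | CON(C)C(=O)C(C)c1cc(OC)c(C)c(OC)c1C(=O)OC | intermediate
14 | methyl 2,4-dimethoxy-3-methyl-6-(3-oxobutan-2-yl)benzoate (racemic) | CC(=O)C(C)c1cc(OC)c(C)c(OC)c1C(=O)OC | intermediate
15 | methyl 6-[(2R,3S)-3-hydroxybutan-2-yl]-2,4-dimethoxy-3-methylbenzoate | COC(=O)c1c(OC)c(C)c(OC)cc1[C@@H](C)[C@H](C)O | intermediate
16 | (3S,4R)-6,8-dimethoxy-3,4,7-trimethyl-3,4-dihydro-1H-isochromen-1-one | COc1cc2[C@@H](C)[C@H](C)OC(=O)c2c(OC)c1C | intermediate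
17 | (3S,4R)-5-bromo-6,8-dimethoxy-3,4,7-trimethyl-3,4-dihydro-1H-isochromen-1-one | COc1c(Br)c2[C@@H](C)[C@H](C)OC(=O)c2c(OC)c1C | intermediate
18 | (3S,4R)-6,8-dimethoxy-3,4,5,7-tetramethyl-3,4-dihydro-1H-isochromen-1-one | COc1c(C)c2[C@@H](C)[C@H](C)OC(=O)c2c(OC)c1C | intermediate
19 | (3S,4R)-6,8-dihydroxy-3,4,5,7-tetramethyl-3,4-dihydro-1H-isochromen-1-one | Oc1c(C)c2[C@@H](C)[C@H](C)OC(=O)c2c(O)c1C | intermediate
20 | (3S,4R)-3,4,5,7-tetramethyl-3,4-dihydro-1H-isochromene-1,6,8-triol (both C1 epimers) | Oc1c(C)c2[C@@H](C)[C@H](C)OC(O)c2c(O)c1C | intermediate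
21 | methyl (R)-3-hydroxybutanoate | COC(=O)C[C@@H](C)O | starting material
22 | methyl (3R)-3-[(tert-butyldimethylsilyl)oxy]butanoate | COC(=O)C[C@@H](C)O[Si](C)(C)C(C)(C)C | intermediate
23 | (3R)-3-[(tert-butyldimethylsilyl)oxy]-N-methoxy-N-methylbutanamide | CON(C)C(=O)C[C@@H](C)O[Si](C)(C)C(C)(C)C | intermediate
24 | methyl acetoacetate | COC(=O)CC(C)=O | starting material
25 | dilithium dianion of methyl acetoacetate | [Li+].[Li+].[CH2-]C(=O)[CH-]C(=O)OC | intermediate
26 | methyl (7R)-7-[(tert-butyldimethylsilyl)oxy]-3,5-dioxooctanoate | COC(=O)CC(=O)CC(=O)C[C@@H](C)O[Si](C)(C)C(C)(C)C | intermediate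
27 | methyl (7R)-7-hydroxy-3,5-dioxooctanoate | COC(=O)CC(=O)CC(=O)C[C@@H](C)O | intermediate
28 | methyl 2-[(2R)-2-methyl-4-oxo-3,4-dihydro-2H-pyran-6-yl]acetate | COC(=O)CC1=CC(=O)C[C@@H](C)O1 | intermediate
29 | 2,4-dihydroxy-6-[(2R,3S)-3-hydroxybutan-2-yl]-3,5-dimethylbenzaldehyde | O=Cc1c(O)c(C)c(O)c(C)c1[C@@H](C)[C@H](C)O | intermediate
30 | methyl 3-{2,4-dihydroxy-6-[(2R,3S)-3-hydroxybutan-2-yl]-3,5-dimethylphenyl}-2-[(2R)-2-methyl-4-oxo-3,4-dihydro-2H-pyran-6-yl]prop-2-enoate (double-bond isomers) | COC(=O)C(=Cc1c(O)c(C)c(O)c(C)c1[C@@H](C)[C@H](C)O)C1=CC(=O)C[C@@H](C)O1 | intermediate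
31 | 7-hydroxy-5-[(2R,3S)-3-hydroxybutan-2-yl]-6,8-dimethyl-3-[(2R)-2-methyl-4-oxo-3,4-dihydro-2H-pyran-6-yl]-2H-chromen-2-one | Cc1c(O)c(C)c2oc(=O)c(C3=CC(=O)C[C@@H](C)O3)cc2c1[C@@H](C)[C@H](C)O | target

## Step count and least certain steps

Total step count: 16. Longest linear sequence: 12 steps (steps 1 to 11, then step 16). The ring C fragment 28 takes 4 steps (12 to 15).

**Step 4 (key step).**
- What may go wrong: the tertiary carbanion is hindered, so the aryl anion may be protonated before it reaches the ester carbonyl. This would give simple α-arylation without acyl transfer. Slow addition to the aryne may let the aryne be consumed by oligomerization. Partial loss of regiocontrol on the trisubstituted aryne is also possible.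
- Fallback: aryne-free, from 1 back to 12. Palladium-catalysed coupling of 1 with the zinc enolate BrZnCH(CH3)CO2CH3 (Pd(dba)2, P(t-Bu)3, THF) would give methyl 2-(3,5-dimethoxy-4-methylphenyl)propanoate F1. Rieche formylation (Cl2CHOCH3, TiCl4, CH2Cl2) can only enter one of the two equivalent positions between the side chain and a methoxy group, giving methyl 2-(2-formyl-3,5-dimethoxy-4-methylphenyl)propanoate F2. Pinnick oxidation (NaClO2, NaH2PO4, 2-methylbut-2-ene) gives 2,4-dimethoxy-6-(1-methoxy-1-oxopropan-2-yl)-3-methylbenzoic acid F3. Methylation of the carboxylate (CH3I, K2CO3, DMF) returns to 12.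

**Step 7.**
- What may go wrong: epimerization of the ketone may be slower than reduction, eroding both diastereo- and enantioselectivity. The enolate may instead be acylated by the neighbouring benzoate, on oxygen or on the methyl carbon, which consumes the ketone. Discrimination may also be weak, because the carbonyl is flanked by two alkyl groups.
- Fallback: from 12 back to 16, setting the benzylic center first and letting it control the reduction.
  - LiOH (1 equiv, aqueous THF) should hydrolyse only the aliphatic ester, to racemic 2-[3,5-dimethoxy-2-(methoxycarbonyl)-4-methylphenyl]propanoic acid F4.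
  - Oxalyl chloride and then Me2NEt generate the ketene methyl 2,4-dimethoxy-3-methyl-6-(1-oxoprop-1-en-2-yl)benzoate F5.
  - (R)-Pantolactone adds to F5 with diastereoselective protonation, the known deracemization of 2-arylpropanoic acids. This gives (3R)-4,4-dimethyl-2-oxooxolan-3-yl (2R)-2-[3,5-dimethoxy-2-(methoxycarbonyl)-4-methylphenyl]propanoate F6.
  - LiOH/H2O2 at 0 °C releases (2R)-2-[3,5-dimethoxy-2-(methoxycarbonyl)-4-methylphenyl]propanoic acid F7.
  - Carbodiimide coupling with MeNHOMe·HCl gives methyl 2,4-dimethoxy-6-{(2R)-1-[methoxy(methyl)amino]-1-oxopropan-2-yl}-3-methylbenzoate F8.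
  - MeMgBr gives methyl 2,4-dimethoxy-3-methyl-6-[(2R)-3-oxobutan-2-yl]benzoate F9.
  - LiBH(s-Bu)3 at −78 °C reduces F9 under Felkin–Anh control, and the alkoxide closes onto the ester to give 16.

**Step 16.**
- What may go wrong: the side-chain hydroxyl may trap the condensation product as a 1-substituted isochromene that opens slowly. Piperidine may open ring C by conjugate addition. The ring C stereocenter may erode by retro-oxa-Michael opening.
- Fallback: build ring C last, from 20 back to 31. Knoevenagel condensation of 20 with methyl acetoacetate 24 (piperidine cat., EtOH) would give 3-acetyl-7-hydroxy-5-[(2R,3S)-3-hydroxybutan-2-yl]-6,8-dimethyl-2H-chromen-2-one F10. Silylation of both hydroxyls (TBSOTf, 2,6-lutidine) gives 3-acetyl-7-[(tert-butyldimethylsilyl)oxy]-5-[(2R,3S)-3-[(tert-butyldimethylsilyl)oxy]butan-2-yl]-6,8-dimethyl-2H-chromen-2-one F11. Its lithium enolate (LiN(SiMe3)2, THF, −78 °C) is acylated by Weinreb amide 23 to the β-diketone 7-[(tert-butyldimethylsilyl)oxy]-5-[(2R,3S)-3-[(tert-butyldimethylsilyl)oxy]butan-2-yl]-3-[(5R)-5-[(tert-butyldimethylsilyl)oxy]-3-oxohexanoyl]-6,8-dimethyl-2H-chromen-2-one F12. Aqueous HF in MeCN removes the three silyl groups and closes ring C by cyclodehydration to 31.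

**Step 11.**
- What may go wrong: the aluminium phenoxide ortho to the carbonyl may deactivate the lactone so that reduction stalls, or warming may cause over-reduction to the benzylic alcohol.
- Fallback: over-reduce and re-oxidize, from 19 back to 20. LiAlH4 in THF at reflux reduces the lactone fully to (2S,3R)-3-[3,5-dihydroxy-2-(hydroxymethyl)-4,6-dimethylphenyl]butan-2-ol F13. MnO2 in CH2Cl2 oxidizes only the benzylic alcohol to the salicylaldehyde, which is 20 in its open form 29.

## Further compounds

F1 | step 4 | methyl 2-(3,5-dimethoxy-4-methylphenyl)propanoate (racemic) | COC(=O)C(C)c1cc(OC)c(C)c(OC)c1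
F2 | step 4 | methyl 2-(2-formyl-3,5-dimethoxy-4-methylphenyl)propanoate (racemic) | COC(=O)C(C)c1cc(OC)c(C)c(OC)c1C=O
F3 | step 4 | 2,4-dimethoxy-6-(1-methoxy-1-oxopropan-2-yl)-3-methylbenzoic acid (racemic) | COC(=O)C(C)c1cc(OC)c(C)c(OC)c1C(=O)O
F4 | step 7 | 2-[3,5-dimethoxy-2-(methoxycarbonyl)-4-methylphenyl]propanoic acid (racemic) | COC(=O)c1c(OC)c(C)c(OC)cc1C(C)C(=O)O
F5 | step 7 | methyl 2,4-dimethoxy-3-methyl-6-(1-oxoprop-1-en-2-yl)benzoate | COC(=O)c1c(OC)c(C)c(OC)cc1C(C)=C=O
F6 | step 7 | (3R)-4,4-dimethyl-2-oxooxolan-3-yl (2R)-2-[3,5-dimethoxy-2-(methoxycarbonyl)-4-methylphenyl]propanoate | COC(=O)c1c(OC)c(C)c(OC)cc1[C@@H](C)C(=O)O[C@H]1C(=O)OCC1(C)C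
F7 | step 7 | (2R)-2-[3,5-dimethoxy-2-(methoxycarbonyl)-4-methylphenyl]propanoic acid | COC(=O)c1c(OC)c(C)c(OC)cc1[C@@H](C)C(=O)O
F8 | step 7 | methyl 2,4-dimethoxy-6-{(2R)-1-[methoxy(methyl)amino]-1-oxopropan-2-yl}-3-methylbenzoate | COC(=O)c1c(OC)c(C)c(OC)cc1[C@@H](C)C(=O)N(C)OC
F9 | step 7 | methyl 2,4-dimethoxy-3-methyl-6-[(2R)-3-oxobutan-2-yl]benzoate | COC(=O)c1c(OC)c(C)c(OC)cc1[C@@H](C)C(C)=O
F10 | step 16 | 3-acetyl-7-hydroxy-5-[(2R,3S)-3-hydroxybutan-2-yl]-6,8-dimethyl-2H-chromen-2-one | CC(=O)c1cc2c([C@@H](C)[C@H](C)O)c(C)c(O)c(C)c2oc1=O
F11 | step 16 | 3-acetyl-7-[(tert-butyldimethylsilyl)oxy]-5-[(2R,3S)-3-[(tert-butyldimethylsilyl)oxy]butan-2-yl]-6,8-dimethyl-2H-chromen-2-one | CC(=O)c1cc2c([C@@H](C)[C@H](C)O[Si](C)(C)C(C)(C)C)c(C)c(O[Si](C)(C)C(C)(C)C)c(C)c2oc1=O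
F12 | step 16 | 7-[(tert-butyldimethylsilyl)oxy]-5-[(2R,3S)-3-[(tert-butyldimethylsilyl)oxy]butan-2-yl]-3-[(5R)-5-[(tert-butyldimethylsilyl)oxy]-3-oxohexanoyl]-6,8-dimethyl-2H-chromen-2-one | O=C(CC(=O)C[C@@H](C)O[Si](C)(C)C(C)(C)C)c1cc2c([C@@H](C)[C@H](C)O[Si](C)(C)C(C)(C)C)c(C)c(O[Si](C)(C)C(C)(C)C)c(C)c2oc1=O
F13 | step 11 | (2S,3R)-3-[3,5-dihydroxy-2-(hydroxymethyl)-4,6-dimethylphenyl]butan-2-ol | OCc1c(O)c(C)c(O)c(C)c1[C@@H](C)[C@H](C)O
A1 | alternative 1 | ethyl 6-[(2R,3S)-3-[(tert-butyldimethylsilyl)oxy]butan-2-yl]-3,5-dimethyl-2,4-dioxocyclohexane-1-carboxylate (ring epimers and enol forms) | CCOC(=O)C1C(=O)C(C)C(=O)C(C)C1[C@@H](C)[C@H](C)O[Si](C)(C)C(C)(C)C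
A2 | alternative 1 | diethyl 2-[(2R,3S)-3-[(tert-butyldimethylsilyl)oxy]-2-methylbutylidene]propanedioate | CCOC(=O)C(=C[C@@H](C)[C@H](C)O[Si](C)(C)C(C)(C)C)C(=O)OCC
A3 | alternative 2 | (2S,3R)-3-{7-hydroxy-6,8-dimethyl-3-[(2R)-2-methyl-4-oxo-3,4-dihydro-2H-pyran-6-yl]-2-oxo-2H-chromen-5-yl}butan-2-yl acetate | Cc1c(O)c(C)c2oc(=O)c(C3=CC(=O)C[C@@H](C)O3)cc2c1[C@@H](C)[C@H](C)OC(C)=O
A4 | alternative 2 | (2S,3R)-3-(3,5-dihydroxy-2,4-dimethylphenyl)butan-2-yl acetate | Cc1c(O)cc([C@@H](C)[C@H](C)OC(C)=O)c(C)c1O
A5 | alternative 2 | methyl 3-(dimethylamino)-2-[(2R)-2-methyl-4-oxo-3,4-dihydro-2H-pyran-6-yl]prop-2-enoate | COC(=O)C(=CN(C)C)C1=CC(=O)C[C@@H](C)O1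
A6 | alternative 3 | methyl 6-[(2R,3S)-3-[(tert-butyldimethylsilyl)oxy]butan-2-yl]-2,4-dihydroxy-3,5-dimethylbenzoate | COC(=O)c1c(O)c(C)c(O)c(C)c1[C@@H](C)[C@H](C)O[Si](C)(C)C(C)(C)C
A7 | alternative 3 | methyl (4R,5S)-5-[(tert-butyldimethylsilyl)oxy]-4-methylhex-2-ynoate | COC(=O)C#C[C@@H](C)[C@H](C)O[Si](C)(C)C(C)(C)C
A8 | alternative 3 | (3Z)-1-methoxy-2-methyl-1,3-bis(trimethylsilyloxy)penta-1,3-diene | COC(O[Si](C)(C)C)=C(C)/C(O[Si](C)(C)C)=C/C
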